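**Retrosynthetic overview**

1. Numbering (guaiane): ring A = cyclopentenone C1–C5 (C3=O, C4–Me); ring B = cycloheptane C1, C5, C6–C10 (C11 on C7, O on C8, Me on C10).
2. Endgame: acetate (C11–O) and methacrylate (C8–O) on diol 21; the C11 carbinol from a methyl ester on C7; C7/C8 from a β-keto ester by catalyst-controlled reduction; 1β-H by equilibration of the enone.
3. Key disconnection: ring B is the formal (4+3) adduct of triene 8 (ring A carrying the exocyclic s-cis diene C6=C5–C1=C10) and siloxyvinyl diazoacetate 11 (C7–C8–C9, with C11 as the ester). The carbene carbon C7 bonds to C6 (and C5) to close a transient spirocyclopropane; its C5–C7 bond, which is not in the target, is cleaved in the Cope shift that forms C9–C10.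
4. Enabling feature: C6 and C10 flank the ring-fusion bond C1–C5, so both can be exocyclic alkene termini on ring A. The three ring B carbons between them carry the pattern of a siloxyvinyl carbene: a carboxyl-level carbon (C11) on C7, oxygen on C8, CH2 at C9.
5. Ring order: ring A is bought with 1; ring B is closed in step 6.

Key step: step 6

Assumption: the sense of induction of Rh2(R-PTAD)4 (step 6) is assigned by analogy with simpler dienes; if it turns out opposite, the enantiomeric catalyst is used and nothing else changes. For RuCl(p-cymene)(TsDPEN) (step 8), whichever enantiomer gives 17 is meant.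

**Route**

Step 1
Reactants: 1 3-ethoxy-2-methylcyclopent-2-en-1-one; 2 acetaldehyde
Product: 4 3-ethoxy-5-(1-hydroxyethyl)-2-methylcyclopent-2-en-1-one (diastereomer mixture), via lithium enolate 3 (not isolated)
Conditions: LiN(iPr)2, THF, −78 °C; 2; AcOH quench
Reagents that add atoms: none
Why: Kinetic deprotonation of the vinylogous ester at its α'-methylene (C1 in guaiane numbering) and aldol addition to acetaldehyde; the two new stereocentres are erased in step 2.

Step 2
Reactants: 4 3-ethoxy-5-(1-hydroxyethyl)-2-methylcyclopent-2-en-1-one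
Product: 6 (E)-3-ethoxy-5-ethylidene-2-methylcyclopent-2-en-1-one, via mesylate 5 (not isolated)
Conditions: MsCl, Et3N, CH2Cl2, 0 °C; then DBU, 23 °C
Reagents that add atoms: none
Why: Mesylation and E1cB elimination give the cross-conjugated alkylidene ketone, for which the E isomer (methyl away from the carbonyl, toward C2) is the thermodynamically favoured geometry; this geometry later places the methyl group outside in the Cope transition state.

Step 3
Reactants: 6 (E)-3-ethoxy-5-ethylidene-2-methylcyclopent-2-en-1-one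
Product: 8 (E)-1-ethoxy-4-ethylidene-2-methyl-3-methylidenecyclopent-1-ene, via lithium β-silyl alkoxide 7 (not isolated)
Conditions: Me3SiCH2Li, THF, −78 → 0 °C; then KOtBu, 23 °C; used freshly
Reagents that add atoms: (trimethylsilyl)methyllithium, [Li]C[Si](C)(C)C
Why: Peterson olefination: 1,2-addition of the silylmethyl nucleophile to the non-enolisable ketone and syn-elimination of the potassium alkoxide under basic conditions that leave the acid-labile alkoxydiene intact; no stereocentre is formed.

Step 4
Reactants: 9 methyl acetoacetate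
Product: 10 methyl 2-diazo-3-oxobutanoate
Conditions: 4-acetamidobenzenesulfonyl azide, Et3N, MeCN, 0 → 23 °C
Reagents that add atoms: 4-acetamidobenzenesulfonyl azide, CC(=O)Nc1ccc(cc1)S(=O)(=O)N=[N+]=[N-]
Why: Regitz diazo transfer to the doubly activated methylene of the β-keto ester.

Step 5
Reactants: 10 methyl 2-diazo-3-oxobutanoate
Product: 11 methyl 3-[(tert-butyldimethylsilyl)oxy]-2-diazobut-3-enoate
Conditions: TBSOTf, Et3N, CH2Cl2, 0 °C
Reagents that add atoms: tert-butyldimethylsilyl trifluoromethanesulfonate, CC(C)(C)[Si](C)(C)OS(=O)(=O)C(F)(F)F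
Why: Soft enolisation of the acetyl group and O-silylation give the donor/acceptor carbene precursor with oxygen already placed on the future C8.

Step 6
Reactants: 8 (E)-1-ethoxy-4-ethylidene-2-methyl-3-methylidenecyclopent-1-ene; 11 methyl 3-[(tert-butyldimethylsilyl)oxy]-2-diazobut-3-enoate
Product: 14 methyl (8S)-6-[(tert-butyldimethylsilyl)oxy]-2-ethoxy-3,8-dimethyl-1,4,7,8-tetrahydroazulene-5-carboxylate, via rhodium carbene 12 (not isolated), via spiro-divinylcyclopropane 13 (not isolated)
Conditions: Rh2(R-PTAD)4 {dirhodium tetrakis[(R)-(1-adamantyl)(N-phthalimido)acetate]} (1 mol %), 8 (1.5 equiv), hexane, 0 → 23 °C, slow addition of 11; then 50 °C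
Reagents that add atoms: none
Why: Rh2(R-PTAD)4 decomposes 11 to rhodium carbene 12, whose carbene carbon (the future C7, carrying the ester that becomes C11) adds to the least hindered double bond of 8, the 1,1-disubstituted C5=C6, forming C6–C7 and C5–C7 in a concerted asynchronous [2+1] closure of spirocyclopropane 13; 13 has its two alkenyl groups cis and undergoes a boat-type [3,3] Cope shift that breaks the C5–C7 bond (absent from the target) and forms C9–C10, so that ring B is closed as a formal (4+3) adduct across C6 and C10. The closest known reaction type is the dirhodium-catalysed tandem cyclopropanation/Cope rearrangement of siloxyvinyl diazoacetates with 1,3-dienes, which tolerates alkoxy- and 2,3-disubstituted dienes. The only stereocentre that persists is C10: the chiral catalyst selects the face of the planar, achiral diene in the cyclopropanation, and the stereospecific boat transition state passes this on to C10 from the E-ethylidene group (methyl outside, hydrogen inside). Three selectivities are needed: site selectivity, secured because the trisubstituted C1=C10 and tetrasubstituted C3=C4 double bonds are too hindered for a donor/acceptor carbene; periselectivity in the Cope step, secured because only the exocyclic C1=C10 bond can fold over the cyclopropane while the endocyclic enol ether is held away by ring A; and face selectivity, secured by the catalyst. Should part of 13 form as the trans-dialkenyl isomer, warming should equilibrate it through reversible homolysis of C5–C7 and funnel it to 14. The activating ester stays in the molecule as C11 and the silyl enol ether leaves oxygen on C8, so no auxiliary group has to be removed.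

Step 7
Reactants: 14 methyl (8S)-6-[(tert-butyldimethylsilyl)oxy]-2-ethoxy-3,8-dimethyl-1,4,7,8-tetrahydroazulene-5-carboxylate
Product: 16 methyl (8S,8aR)-3,8-dimethyl-2,6-dioxo-1,2,4,5,6,7,8,8a-octahydroazulene-5-carboxylate (C5 epimers and enol), via C1-epimer 15 (not isolated)
Conditions: 1 M HCl, THF, 23 °C; then DBU (2 equiv), toluene, 50 °C
Reagents that add atoms: water, O
Why: Acid hydrolysis of both enol ethers, with protonation of the alkoxydiene at C1, gives the conjugated enone and the β-keto ester, and base equilibration through the dienolate should favour the 1β-H epimer, in which the C10 methyl group is anti to C5 and ring B is spared a second gauche interaction; C7 remains labile as a β-keto ester and is fixed in step 8.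

Step 8
Reactants: 16 methyl (8S,8aR)-3,8-dimethyl-2,6-dioxo-1,2,4,5,6,7,8,8a-octahydroazulene-5-carboxylate
Product: 17 methyl (5S,6R,8S,8aR)-6-hydroxy-3,8-dimethyl-2-oxo-1,2,4,5,6,7,8,8a-octahydroazulene-5-carboxylate
Conditions: RuCl(p-cymene)(TsDPEN) (2 mol %, enantiomer chosen for the configuration of 17), HCO2H/Et3N (5:2), CH2Cl2, 30 °C
Reagents that add atoms: none
Why: Noyori–Ikariya asymmetric transfer hydrogenation with dynamic kinetic resolution: the catalyst sets C8 (R) by face selection at the ketone while C7 epimerises through the enol, and hydride delivery anti to the ester group should give the cis (7S,8R) hydroxy ester as with other cyclic β-keto esters; the hindered tetrasubstituted enone should not be reduced.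

Step 9
Reactants: 17 methyl (5S,6R,8S,8aR)-6-hydroxy-3,8-dimethyl-2-oxo-1,2,4,5,6,7,8,8a-octahydroazulene-5-carboxylate
Product: 18 methyl (5S,6R,8S,8aR)-2,6-dihydroxy-3,8-dimethyl-1,2,4,5,6,7,8,8a-octahydroazulene-5-carboxylate (C2 epimers)
Conditions: NaBH4, CeCl3·7H2O, MeOH, −20 °C
Reagents that add atoms: none
Why: Luche 1,2-reduction converts the enone carbonyl into an allylic alcohol so that it survives the Grignard step; the new C3 configuration is irrelevant because C3 is reoxidised in step 11.

Step 10
Reactants: 18 methyl (5S,6R,8S,8aR)-2,6-dihydroxy-3,8-dimethyl-1,2,4,5,6,7,8,8a-octahydroazulene-5-carboxylate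
Product: 20 (5S,6R,8S,8aR)-5-(2-hydroxypropan-2-yl)-3,8-dimethyl-1,2,4,5,6,7,8,8a-octahydroazulene-2,6-diol (C2 epimers), via methyl ketone 19 (not isolated)
Conditions: MeMgBr (6 equiv), THF, 0 → 23 °C; NH4Cl quench
Reagents that add atoms: methylmagnesium bromide, C[Mg]Br
Why: Twofold Grignard addition to the methyl ester through the methyl ketone builds the C11 dimethyl carbinol, the two hydroxyl groups being protected in situ as magnesium alkoxides; C7 loses its acidifying ester and is thereby locked.

Step 11
Reactants: 20 (5S,6R,8S,8aR)-5-(2-hydroxypropan-2-yl)-3,8-dimethyl-1,2,4,5,6,7,8,8a-octahydroazulene-2,6-diol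
Product: 21 (5S,6R,8S,8aR)-6-hydroxy-5-(2-hydroxypropan-2-yl)-3,8-dimethyl-4,5,6,7,8,8a-hexahydroazulen-2(1H)-one
Conditions: MnO2, CH2Cl2, 23 °C
Reagents that add atoms: none
Why: MnO2 oxidises only the allylic C3 alcohol and restores the enone, leaving the saturated secondary C8 and tertiary C11 alcohols untouched.

Step 12
Reactants: 21 (5S,6R,8S,8aR)-6-hydroxy-5-(2-hydroxypropan-2-yl)-3,8-dimethyl-4,5,6,7,8,8a-hexahydroazulen-2(1H)-one
Product: 22 (5S,6R,8S,8aR)-5-(2-hydroxypropan-2-yl)-3,8-dimethyl-2-oxo-1,2,4,5,6,7,8,8a-octahydroazulen-6-yl 2-methylprop-2-enoate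
Conditions: methacrylic anhydride, Et3N, DMAP (cat.), CH2Cl2, 0 °C
Reagents that add atoms: methacrylic anhydride, CC(=C)C(=O)OC(=O)C(C)=C
Why: DMAP-catalysed acyl transfer esterifies the secondary C8 hydroxyl selectively, because the tertiary C11 hydroxyl does not react under these conditions.

Step 13
Reactants: 22 (5S,6R,8S,8aR)-5-(2-hydroxypropan-2-yl)-3,8-dimethyl-2-oxo-1,2,4,5,6,7,8,8a-octahydroazulen-6-yl 2-methylprop-2-enoate
Product: 23 (5S,6R,8S,8aR)-5-(2-acetoxypropan-2-yl)-3,8-dimethyl-2-oxo-1,2,4,5,6,7,8,8a-octahydroazulen-6-yl 2-methylprop-2-enoate (target; guaiane numbering 1R,7S,8R,10S)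
Conditions: Ac2O, Sc(OTf)3 (2 mol %), MeCN, −20 °C
Reagents that add atoms: acetic anhydride, CC(=O)OC(C)=O
Why: Lewis acid-catalysed acetylation (Sc(OTf)3/Ac2O) acylates the hindered tertiary alcohol at low temperature, where ionisation and elimination to the isopropenyl compound should stay slow.

**Compound list**

1 | 3-ethoxy-2-methylcyclopent-2-en-1-one | CCOC1=C(C)C(=O)CC1 | starting material
2 | acetaldehyde | CC=O | starting material
3 | lithium enolate of 1 | CCOC1=C(C)C([O-])=CC1.[Li+] | intermediate
4 | 3-ethoxy-5-(1-hydroxyethyl)-2-methylcyclopent-2-en-1-one (diastereomer mixture) | CCOC1=C(C)C(=O)C(C(C)O)C1 | intermediate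
5 | 1-(4-ethoxy-3-methyl-2-oxocyclopent-3-en-1-yl)ethyl methanesulfonate | CCOC1=C(C)C(=O)C(C(C)OS(C)(=O)=O)C1 | intermediate
6 | (E)-3-ethoxy-5-ethylidene-2-methylcyclopent-2-en-1-one | CCOC1=C(C)C(=O)/C(=C/C)C1 | intermediate
7 | lithium (E)-3-ethoxy-5-ethylidene-2-methyl-1-[(trimethylsilyl)methyl]cyclopent-2-en-1-olate | CCOC1=C(C)C([O-])(C[Si](C)(C)C)/C(=C/C)C1.[Li+] | intermediate
8 | (E)-1-ethoxy-4-ethylidene-2-methyl-3-methylidenecyclopent-1-ene | CCOC1=C(C)C(=C)/C(=C/C)C1 | intermediate
9 | methyl acetoacetate | COC(=O)CC(C)=O | starting material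
10 | methyl 2-diazo-3-oxobutanoate | COC(=O)C(=[N+]=[N-])C(C)=O | intermediate
11 | methyl 3-[(tert-butyldimethylsilyl)oxy]-2-diazobut-3-enoate | COC(=O)C(=[N+]=[N-])C(=C)O[Si](C)(C)C(C)(C)C | intermediate
12 | rhodium carbene from 11 (one rhodium atom of the Rh2(R-PTAD)4 core shown, carboxylate ligands omitted) | COC(=O)C(=[Rh])C(=C)O[Si](C)(C)C(C)(C)C | intermediate
13 | methyl (1S,3R)-1-{1-[(tert-butyldimethylsilyl)oxy]ethenyl}-5-ethoxy-7-[(E)-ethylidene]-4-methylspiro[2.4]hept-4-ene-1-carboxylate | CCOC1=C(C)[C@@]2(C[C@@]2(C(=O)OC)C(=C)O[Si](C)(C)C(C)(C)C)/C(=C/C)C1 | intermediate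
14 | methyl (8S)-6-[(tert-butyldimethylsilyl)oxy]-2-ethoxy-3,8-dimethyl-1,4,7,8-tetrahydroazulene-5-carboxylate | COC(=O)C1=C(O[Si](C)(C)C(C)(C)C)C[C@H](C)C2=C(C1)C(C)=C(OCC)C2 | intermediate
15 | methyl (8S,8aS)-3,8-dimethyl-2,6-dioxo-1,2,4,5,6,7,8,8a-octahydroazulene-5-carboxylate (C1-epimer of 16) | COC(=O)C1C(=O)C[C@H](C)[C@@H]2CC(=O)C(C)=C2C1 | intermediate
16 | methyl (8S,8aR)-3,8-dimethyl-2,6-dioxo-1,2,4,5,6,7,8,8a-octahydroazulene-5-carboxylate (C5 epimers and enol) | COC(=O)C1C(=O)C[C@H](C)[C@H]2CC(=O)C(C)=C2C1 | intermediate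
17 | methyl (5S,6R,8S,8aR)-6-hydroxy-3,8-dimethyl-2-oxo-1,2,4,5,6,7,8,8a-octahydroazulene-5-carboxylate | O[C@@H]1C[C@H](C)[C@H]2CC(=O)C(C)=C2C[C@@H]1C(=O)OC | intermediate
18 | methyl (5S,6R,8S,8aR)-2,6-dihydroxy-3,8-dimethyl-1,2,4,5,6,7,8,8a-octahydroazulene-5-carboxylate (C2 epimers) | O[C@@H]1C[C@H](C)[C@H]2CC(O)C(C)=C2C[C@@H]1C(=O)OC | intermediate
19 | 1-[(5S,6R,8S,8aR)-2,6-dihydroxy-3,8-dimethyl-1,2,4,5,6,7,8,8a-octahydroazulen-5-yl]ethan-1-one (present as its bromomagnesium alkoxide) | O[C@@H]1C[C@H](C)[C@H]2CC(O)C(C)=C2C[C@@H]1C(C)=O | intermediate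
20 | (5S,6R,8S,8aR)-5-(2-hydroxypropan-2-yl)-3,8-dimethyl-1,2,4,5,6,7,8,8a-octahydroazulene-2,6-diol (C2 epimers) | O[C@@H]1C[C@H](C)[C@H]2CC(O)C(C)=C2C[C@@H]1C(C)(C)O | intermediate
21 | (5S,6R,8S,8aR)-6-hydroxy-5-(2-hydroxypropan-2-yl)-3,8-dimethyl-4,5,6,7,8,8a-hexahydroazulen-2(1H)-one | O[C@@H]1C[C@H](C)[C@H]2CC(=O)C(C)=C2C[C@@H]1C(C)(C)O | intermediate
22 | (5S,6R,8S,8aR)-5-(2-hydroxypropan-2-yl)-3,8-dimethyl-2-oxo-1,2,4,5,6,7,8,8a-octahydroazulen-6-yl 2-methylprop-2-enoate | C=C(C)C(=O)O[C@@H]1C[C@H](C)[C@H]2CC(=O)C(C)=C2C[C@@H]1C(C)(C)O | intermediate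
23 | (5S,6R,8S,8aR)-5-(2-acetoxypropan-2-yl)-3,8-dimethyl-2-oxo-1,2,4,5,6,7,8,8a-octahydroazulen-6-yl 2-methylprop-2-enoate | C=C(C)C(=O)O[C@@H]1C[C@H](C)[C@H]2CC(=O)C(C)=C2C[C@@H]1C(C)(C)OC(C)=O | target

**Step count and risks**

Total step count: 13. Longest linear sequence: 11 steps (steps 1–3 and 6–13); steps 4 and 5 prepare the second fragment.

Most likely to fail, step 6 (key step). The very electron-rich alkoxy triene may divert the electrophilic carbene into zwitterionic addition instead of clean cyclopropanation, and the chiral catalyst may differentiate the two faces of the flat diene poorly. In the fallback the absolute configuration comes from step 8 instead of step 6. Triene 8 and diazo ester 11 are combined with achiral Rh2(OPiv)4 in pentane, the most forgiving catalyst class for this tandem reaction. This gives 14 together with its enantiomer, methyl (8R)-6-[(tert-butyldimethylsilyl)oxy]-2-ethoxy-3,8-dimethyl-1,4,7,8-tetrahydroazulene-5-carboxylate F1. Hydrolysis and equilibration as in step 7 give 16 and its enantiomer, methyl (8R,8aS)-3,8-dimethyl-2,6-dioxo-1,2,4,5,6,7,8,8a-octahydroazulene-5-carboxylate F2. The transfer hydrogenation of step 8 then acts as a divergent resolution: the catalyst should impose 8R on both enantiomers and so turn them into diastereomers, 17 and methyl (5S,6R,8R,8aS)-6-hydroxy-3,8-dimethyl-2-oxo-1,2,4,5,6,7,8,8a-octahydroazulene-5-carboxylate F3, which are separated by chromatography. This fallback sets out from 8 and 11 and comes back to the route at 17.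

Second, step 7. Equilibration at C1 may stop at an unfavourable epimer ratio, because the preference for the 1β-H epimer rests on little more than one gauche interaction. In the fallback C1 is set kinetically by hydroxyl-directed hydrogenation. Hydroxy ester 17, as its C1 mixture, is ketalised with ethylene glycol and TsOH in benzene, with the usual shift of the double bond to the ring fusion (C1=C5). This gives methyl (5S,6R,8S)-6-hydroxy-3,8-dimethyl-3,4,5,6,7,8-hexahydro-1H-spiro[azulene-2,2'-[1,3]dioxolane]-5-carboxylate F4. Hydrogenation with [Ir(cod)(PCy3)(py)]PF6 and H2 in CH2Cl2 should add hydrogen to C1 and C5 from the face of the C8 hydroxyl, giving the cis-fused ketal methyl 6-hydroxy-3,8-dimethyloctahydro-1H-spiro[azulene-2,2'-[1,3]dioxolane]-5-carboxylate F5. Aqueous HCl in acetone frees the ketone, methyl 6-hydroxy-3,8-dimethyl-2-oxodecahydroazulene-5-carboxylate F6. Saegusa–Ito oxidation follows: TMSOTf and Et3N give the more substituted silyl enol ether, methyl 3,8-dimethyl-2,6-bis[(trimethylsilyl)oxy]-1,3a,4,5,6,7,8,8a-octahydroazulene-5-carboxylate F7, and Pd(OAc)2 in MeCN with mildly acidic work-up reinstalls the C4=C5 double bond. This fallback sets out from 17 and comes back at 17, now with 1β-H fixed.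

Third, step 8. Catalyst control over C8 may be insufficient next to the existing stereocentres, the dynamic resolution at C7 may give the trans isomer, or the enone may be partly reduced. The fallback uses substrate control. Cycloadduct 14 is treated with MeLi (3 equiv, THF, −78 °C), which should attack only the ester because both carbonyl groups are still masked as enol ethers. This gives 2-[(8S)-6-[(tert-butyldimethylsilyl)oxy]-2-ethoxy-3,8-dimethyl-1,4,7,8-tetrahydroazulen-5-yl]propan-2-ol F8. 1 M HCl in THF followed by DBU unmasks and equilibrates it to (5R,8S,8aR)-5-(2-hydroxypropan-2-yl)-3,8-dimethyl-4,5,8,8a-tetrahydroazulene-2,6(1H,7H)-dione F9; C1 is set as in step 7, and C7, now α to the C8 ketone, should settle with the bulky carbinol group pseudo-equatorial. LiBH(sBu)3 in THF at −78 °C should deliver hydride to C8 anti to the C7 substituent and give the cis diol 21. This fallback sets out from 14 and comes back at 21, bypassing steps 7 to 11.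

Further compounds
F1 | step 6 | methyl (8R)-6-[(tert-butyldimethylsilyl)oxy]-2-ethoxy-3,8-dimethyl-1,4,7,8-tetrahydroazulene-5-carboxylate (enantiomer of 14) | COC(=O)C1=C(O[Si](C)(C)C(C)(C)C)C[C@@H](C)C2=C(C1)C(C)=C(OCC)C2
F2 | step 6 | methyl (8R,8aS)-3,8-dimethyl-2,6-dioxo-1,2,4,5,6,7,8,8a-octahydroazulene-5-carboxylate (enantiomer of 16) | COC(=O)C1C(=O)C[C@@H](C)[C@@H]2CC(=O)C(C)=C2C1
F3 | step 6 | methyl (5S,6R,8R,8aS)-6-hydroxy-3,8-dimethyl-2-oxo-1,2,4,5,6,7,8,8a-octahydroazulene-5-carboxylate | O[C@@H]1C[C@@H](C)[C@@H]2CC(=O)C(C)=C2C[C@@H]1C(=O)OC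
F4 | step 7 | methyl (5S,6R,8S)-6-hydroxy-3,8-dimethyl-3,4,5,6,7,8-hexahydro-1H-spiro[azulene-2,2'-[1,3]dioxolane]-5-carboxylate (C3 epimers) | O[C@@H]1C[C@H](C)C2=C(C[C@@H]1C(=O)OC)C(C)C3(C2)OCCO3
F5 | step 7 | methyl 6-hydroxy-3,8-dimethyloctahydro-1H-spiro[azulene-2,2'-[1,3]dioxolane]-5-carboxylate (cis-fused; 1β-H and 5β-H in guaiane numbering; C3 epimers) | O[C@@H]1C[C@H](C)[C@H]2CC3(OCCO3)C(C)[C@H]2C[C@@H]1C(=O)OC
F6 | step 7 | methyl 6-hydroxy-3,8-dimethyl-2-oxodecahydroazulene-5-carboxylate (cis-fused; 1β-H and 5β-H in guaiane numbering; C3 epimers) | O[C@@H]1C[C@H](C)[C@H]2CC(=O)C(C)[C@H]2C[C@@H]1C(=O)OC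
F7 | step 7 | methyl 3,8-dimethyl-2,6-bis[(trimethylsilyl)oxy]-1,3a,4,5,6,7,8,8a-octahydroazulene-5-carboxylate (cis-fused) | C[Si](C)(C)O[C@@H]1C[C@H](C)[C@H]2CC(O[Si](C)(C)C)=C(C)[C@H]2C[C@@H]1C(=O)OC
F8 | step 8 | 2-[(8S)-6-[(tert-butyldimethylsilyl)oxy]-2-ethoxy-3,8-dimethyl-1,4,7,8-tetrahydroazulen-5-yl]propan-2-ol | CC(C)(O)C1=C(O[Si](C)(C)C(C)(C)C)C[C@H](C)C2=C(C1)C(C)=C(OCC)C2
F9 | step 8 | (5R,8S,8aR)-5-(2-hydroxypropan-2-yl)-3,8-dimethyl-4,5,8,8a-tetrahydroazulene-2,6(1H,7H)-dione | O=C1C[C@H](C)[C@H]2CC(=O)C(C)=C2C[C@@H]1C(C)(C)O
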